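## Retrosynthetic overview
1. The target comes from a tris-MOM diaryl ether by acid-catalysed loss of three MOM groups. That ether is cut at the C–O bond (Ullmann) into a ring A phenol and a ring B aryl iodide.
2. Both coupling handles (OH on ring A, I on ring B) come from directed ortho-lithiation next to an OMOM group of the two reverse-farnesylated arenes.
3. The ring A catechol comes from the para-alkylphenol by tyrosinase (copper monophenol monooxygenase) ortho-hydroxylation.
4. Each quaternary centre comes from an NHC–copper-catalysed enantioselective SN2' arylation of one common electrophile, (E,E)-farnesyl diethyl phosphate, with an aryl(diethyl)alane. The (R) centre is set first, and the (S) centre is set with the mirror-image ligand.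
5. No ring is formed. Ring A is 4-bromophenol, ring B is 2-bromophenol, and both C15 chains with their E-alkenes come from (E,E)-farnesol.

Ligand: L is (4S,5S)-1-mesityl-4,5-diphenyl-3-(2-sulfonatophenyl)-4,5-dihydroimidazolium, a zwitterionic NHC precursor made from (S,S)-1,2-diphenylethane-1,2-diamine. ent-L is its (4R,5R) mirror image. Both are used in catalytic amount only.

Assumption: L is taken to give the (R) centre and ent-L the (S) centre, by analogy with aryl additions to geranyl-type phosphates; if the first chiral HPLC/rotation check shows the opposite sense, the two ligands are exchanged and nothing else changes.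

## Route

Step 1
Reactants: 1 (2E,6E)-farnesol
Product: 2 diethyl (2E,6E)-3,7,11-trimethyldodeca-2,6,10-trien-1-yl phosphate
Conditions: ClP(O)(OEt)2, Et3N, DMAP (cat.), CH2Cl2, 0 °C to rt
Reagents that add atoms: diethyl chlorophosphate CCOP(=O)(Cl)OCC
Why: DMAP-catalysed O-phosphorylation of a primary allylic alcohol takes place at oxygen only, so both E-alkenes are kept and the leaving group for the allylic substitutions is installed.

Step 2
Reactants: 3 4-bromophenol
Product: 4 (4-bromophenoxy)(tert-butyl)dimethylsilane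
Conditions: TBSCl, imidazole, DMF, rt
Reagents that add atoms: tert-butyldimethylsilyl chloride CC(C)(C)[Si](C)(C)Cl
Why: Imidazole-promoted silyl ether protection masks the acidic OH with a group that survives n-BuLi and Et2AlCl and is later removed by fluoride without acid.

Step 3
Reactants: 4 (4-bromophenoxy)(tert-butyl)dimethylsilane; 2 diethyl (2E,6E)-farnesyl phosphate
Product: 7 tert-butyl(dimethyl){4-[(3R,6E)-3,7,11-trimethyldodeca-1,6,10-trien-3-yl]phenoxy}silane, via aryllithium 5 (not isolated), via aryl(diethyl)alane 6 (not isolated)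
Conditions: 4 (2 equiv), n-BuLi, THF, −78 °C; Et2AlCl, −78 °C to rt; then 2, CuCl2·2H2O (5 mol %), L (5.5 mol %), THF, −30 °C, 24 h; aq. potassium sodium tartrate
Reagents that add atoms: none
Why: After halogen–lithium exchange and Li-to-Al transmetallation, the NHC–copper-catalysed enantioselective allylic substitution (SN2') transfers aryl rather than ethyl to C3 of the E-allylic phosphate, the divalent copper salt being reduced in situ to the active monovalent copper–NHC aryl species whose chiral pocket selects one alkene face and sets the (R) quaternary centre.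

Step 4
Reactants: 7 the (R)-TBS ether
Product: 8 4-[(3R,6E)-3,7,11-trimethyldodeca-1,6,10-trien-3-yl]phenol
Conditions: Bu4NF, THF, 0 °C; er by chiral HPLC (preparative chiral SFC polish if below 98:2)
Reagents that add atoms: none
Why: Fluoride-mediated desilylation is driven by the Si–F bond and touches neither the alkenes nor the non-epimerisable quaternary centre.

Step 5
Reactants: 8 4-[(3R,6E)-3,7,11-trimethyldodeca-1,6,10-trien-3-yl]phenol
Product: 10 4-[(3R,6E)-3,7,11-trimethyldodeca-1,6,10-trien-3-yl]benzene-1,2-diol, via o-quinone 9 (not isolated)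
Conditions: mushroom tyrosinase (Agaricus bisporus, immobilised on an epoxy-acrylic resin), O2 (1 atm), CH2Cl2/NaH2PO4–Na2HPO4 buffer pH 7, 25 °C; then Na2S2O4, THF–H2O, rt
Reagents that add atoms: dioxygen O=O
Why: Tyrosinase, a copper-dependent monophenol monooxygenase (oxidoreductase class, EC 1.14.18.1), performs enzymatic ortho-hydroxylation of para-alkylphenols, including 4-tert-alkyl and long-chain lipophilic ones in biphasic media; it places one O atom on either of the two equivalent ortho positions, ignores the three C=C bonds, and gives a fairly stable 4-tert-alkyl o-quinone that dithionite reduces to the catechol.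

Step 6
Reactants: 10 the (R)-catechol
Product: 11 1,2-bis(methoxymethoxy)-4-[(3R,6E)-3,7,11-trimethyldodeca-1,6,10-trien-3-yl]benzene
Conditions: MOMCl (3 equiv), i-Pr2NEt, CH2Cl2, 0 °C to rt, argon
Reagents that add atoms: chloromethyl methyl ether COCCl
Why: Double O-alkylation (MOM acetal protection) removes the oxidation-prone catechol protons and installs the directing groups for the next lithiation.

Step 7
Reactants: 11 the (R)-bis-MOM ether
Product: 14 2,3-bis(methoxymethoxy)-5-[(3R,6E)-3,7,11-trimethyldodeca-1,6,10-trien-3-yl]phenol, via aryllithium 12 (not isolated), via lithium aryltrimethoxyborate 13 (not isolated)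
Conditions: n-BuLi, THF, 0 °C, 1.5 h; B(OMe)3, −78 °C to rt; 30% H2O2, aq. NaOH, 0 °C
Reagents that add atoms: hydrogen peroxide OO
Why: Directed ortho-metalation occurs only at the OMOM-flanked position meta to the side chain, because the other ortho site is blocked by the tert-alkyl group, and the borylation/alkaline peroxide oxidation that follows gives the phenol under conditions that do not epoxidise unactivated alkenes.

Step 8
Reactants: 15 2-bromophenol
Product: 16 1-bromo-2-(methoxymethoxy)benzene
Conditions: MOMCl, i-Pr2NEt, CH2Cl2, 0 °C to rt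
Reagents that add atoms: chloromethyl methyl ether COCCl
Why: MOM acetal protection masks the OH for the organometallic steps and serves later as the ortho-directing group.

Step 9
Reactants: 16 1-bromo-2-(methoxymethoxy)benzene; 2 diethyl (2E,6E)-farnesyl phosphate
Product: 19 1-(methoxymethoxy)-2-[(3S,6E)-3,7,11-trimethyldodeca-1,6,10-trien-3-yl]benzene, via aryllithium 17 (not isolated), via aryl(diethyl)alane 18 (not isolated)
Conditions: 16 (2 equiv), n-BuLi, THF, −78 °C; Et2AlCl, −78 °C to rt; then 2, CuCl2·2H2O (5 mol %), ent-L (5.5 mol %), THF, −15 °C, 48 h; aq. potassium sodium tartrate; er by chiral HPLC (chiral SFC polish if below 98:2)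
Reagents that add atoms: none
Why: This is the same NHC–copper-catalysed enantioselective allylic substitution (SN2') as in step 3, run warmer and longer for the ortho-substituted aryl group, and the mirror-image ligand exposes the opposite face of the same E-phosphate and so sets the (S) quaternary centre.

Step 10
Reactants: 19 the (S)-MOM ether
Product: 21 1-iodo-2-(methoxymethoxy)-3-[(3S,6E)-3,7,11-trimethyldodeca-1,6,10-trien-3-yl]benzene, via aryllithium 20 (not isolated)
Conditions: n-BuLi, TMEDA, Et2O, 0 °C, 2 h; I2, THF, −78 °C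
Reagents that add atoms: iodine II
Why: Directed ortho-metalation can reach only the single free position next to OMOM (there are no benzylic protons, and allylic metalation is much slower), and the iodine quench of the aryllithium is instantaneous at −78 °C.

Step 11
Reactants: 14 the ring A phenol; 21 the ring B aryl iodide
Product: 22 1-{2,3-bis(methoxymethoxy)-5-[(3R,6E)-3,7,11-trimethyldodeca-1,6,10-trien-3-yl]phenoxy}-2-(methoxymethoxy)-3-[(3S,6E)-3,7,11-trimethyldodeca-1,6,10-trien-3-yl]benzene
Conditions: CuI (15 mol %), N,N-dimethylglycine (45 mol %), Cs2CO3 (2 equiv), 1,4-dioxane, 95 °C, argon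
Reagents that add atoms: none
Why: The amino-acid-ligated Ullmann diaryl ether coupling pairs the more electron-rich arene as phenoxide with the less electron-rich arene as iodide, uses monovalent copper and so avoids Heck chemistry at the vinyl groups, and leaves MOM ethers, alkenes and both quaternary centres intact.

Step 12
Reactants: 22 the tris-MOM diaryl ether
Product: 23 3-{2-hydroxy-3-[(3S,6E)-3,7,11-trimethyldodeca-1,6,10-trien-3-yl]phenoxy}-5-[(3R,6E)-3,7,11-trimethyldodeca-1,6,10-trien-3-yl]benzene-1,2-diol (CNP0325484.1)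
Conditions: conc. HCl (cat.), degassed MeOH–THF (3:1), 40 °C, argon
Reagents that add atoms: none
Why: Acid-catalysed transacetalisation to methanol cleaves phenolic MOM ethers at an acidity too low to protonate tri- or monosubstituted alkenes, and no five- or six-membered ether can close from the ring B phenol onto the chain, so the polyene chains and both stereocentres reach the target unchanged.

## Compound list
1 | (2E,6E)-farnesol | OC/C=C(\C)CC/C=C(\C)CCC=C(C)C | starting material
2 | diethyl (2E,6E)-3,7,11-trimethyldodeca-2,6,10-trien-1-yl phosphate | CCOP(=O)(OCC)OC/C=C(\C)CC/C=C(\C)CCC=C(C)C | intermediate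
3 | 4-bromophenol | Oc1ccc(Br)cc1 | starting material
4 | (4-bromophenoxy)(tert-butyl)dimethylsilane | CC(C)(C)[Si](C)(C)Oc1ccc(Br)cc1 | intermediate
5 | {4-[tert-butyl(dimethyl)silyloxy]phenyl}lithium | [Li]c1ccc(O[Si](C)(C)C(C)(C)C)cc1 | intermediate
6 | {4-[tert-butyl(dimethyl)silyloxy]phenyl}(diethyl)alane | CC[Al](CC)c1ccc(O[Si](C)(C)C(C)(C)C)cc1 | intermediate
7 | tert-butyl(dimethyl){4-[(3R,6E)-3,7,11-trimethyldodeca-1,6,10-trien-3-yl]phenoxy}silane | C=C[C@@](C)(CC/C=C(\C)CCC=C(C)C)c1ccc(O[Si](C)(C)C(C)(C)C)cc1 | intermediate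
8 | 4-[(3R,6E)-3,7,11-trimethyldodeca-1,6,10-trien-3-yl]phenol | C=C[C@@](C)(CC/C=C(\C)CCC=C(C)C)c1ccc(O)cc1 | intermediate
9 | 4-[(3R,6E)-3,7,11-trimethyldodeca-1,6,10-trien-3-yl]cyclohexa-3,5-diene-1,2-dione | C=C[C@@](C)(CC/C=C(\C)CCC=C(C)C)C1=CC(=O)C(=O)C=C1 | intermediate
10 | 4-[(3R,6E)-3,7,11-trimethyldodeca-1,6,10-trien-3-yl]benzene-1,2-diol | C=C[C@@](C)(CC/C=C(\C)CCC=C(C)C)c1ccc(O)c(O)c1 | intermediate
11 | 1,2-bis(methoxymethoxy)-4-[(3R,6E)-3,7,11-trimethyldodeca-1,6,10-trien-3-yl]benzene | C=C[C@@](C)(CC/C=C(\C)CCC=C(C)C)c1ccc(OCOC)c(OCOC)c1 | intermediate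
12 | {2,3-bis(methoxymethoxy)-5-[(3R,6E)-3,7,11-trimethyldodeca-1,6,10-trien-3-yl]phenyl}lithium | C=C[C@@](C)(CC/C=C(\C)CCC=C(C)C)c1cc(OCOC)c(OCOC)c([Li])c1 | intermediate
13 | lithium {2,3-bis(methoxymethoxy)-5-[(3R,6E)-3,7,11-trimethyldodeca-1,6,10-trien-3-yl]phenyl}trimethoxyborate | [Li+].C=C[C@@](C)(CC/C=C(\C)CCC=C(C)C)c1cc(OCOC)c(OCOC)c([B-](OC)(OC)OC)c1 | intermediate
14 | 2,3-bis(methoxymethoxy)-5-[(3R,6E)-3,7,11-trimethyldodeca-1,6,10-trien-3-yl]phenol | C=C[C@@](C)(CC/C=C(\C)CCC=C(C)C)c1cc(OCOC)c(OCOC)c(O)c1 | intermediate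
15 | 2-bromophenol | Oc1ccccc1Br | starting material
16 | 1-bromo-2-(methoxymethoxy)benzene | COCOc1ccccc1Br | intermediate
17 | [2-(methoxymethoxy)phenyl]lithium | COCOc1ccccc1[Li] | intermediate
18 | diethyl[2-(methoxymethoxy)phenyl]alane | CC[Al](CC)c1ccccc1OCOC | intermediate
19 | 1-(methoxymethoxy)-2-[(3S,6E)-3,7,11-trimethyldodeca-1,6,10-trien-3-yl]benzene | COCOc1ccccc1[C@](C)(C=C)CC/C=C(\C)CCC=C(C)C | intermediate
20 | {2-(methoxymethoxy)-3-[(3S,6E)-3,7,11-trimethyldodeca-1,6,10-trien-3-yl]phenyl}lithium | COCOc1c([Li])cccc1[C@](C)(C=C)CC/C=C(\C)CCC=C(C)C | intermediate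
21 | 1-iodo-2-(methoxymethoxy)-3-[(3S,6E)-3,7,11-trimethyldodeca-1,6,10-trien-3-yl]benzene | COCOc1c(I)cccc1[C@](C)(C=C)CC/C=C(\C)CCC=C(C)C | intermediate
22 | 1-{2,3-bis(methoxymethoxy)-5-[(3R,6E)-3,7,11-trimethyldodeca-1,6,10-trien-3-yl]phenoxy}-2-(methoxymethoxy)-3-[(3S,6E)-3,7,11-trimethyldodeca-1,6,10-trien-3-yl]benzene | C=C[C@@](C)(CC/C=C(\C)CCC=C(C)C)c1cc(OCOC)c(OCOC)c(Oc2cccc([C@](C)(C=C)CC/C=C(\C)CCC=C(C)C)c2OCOC)c1 | intermediate
23 | 3-{2-hydroxy-3-[(3S,6E)-3,7,11-trimethyldodeca-1,6,10-trien-3-yl]phenoxy}-5-[(3R,6E)-3,7,11-trimethyldodeca-1,6,10-trien-3-yl]benzene-1,2-diol | C=C[C@@](C)(CC/C=C(\C)CCC=C(C)C)c1cc(O)c(O)c(Oc2cccc([C@](C)(C=C)CC/C=C(\C)CCC=C(C)C)c2O)c1 | target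

## Summary
Total step count: 12.
Longest linear sequence: 8 steps (step 2 or step 1, then 3, 4, 5, 6, 7, 11, 12). The ring B branch is steps 8, 9 and 10 and joins at step 11.

## The three steps most likely to fail

**Step 9.** The ortho-alkoxy aryl group is hindered, and its MOM oxygen can chelate aluminium, so aryl transfer may be slow or poorly enantioselective.
- The fallback inverts the polarity of the allylic substitution: the hindered arene sits on the electrophile and the C11 chain becomes the nucleophile. It sets out from 16 and comes back at 19.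
- Br/Li exchange on 16 (n-BuLi, giving 17) and acylation with N-methoxy-N-methylacetamide give 1-[2-(methoxymethoxy)phenyl]ethanone F1.
- Horner–Wadsworth–Emmons olefination (triethyl phosphonoacetate, NaH, THF) and chromatographic removal of the Z isomer give ethyl (2E)-3-[2-(methoxymethoxy)phenyl]but-2-enoate F2.
- Reduction with i-Bu2AlH gives (2E)-3-[2-(methoxymethoxy)phenyl]but-2-en-1-ol F3.
- ClP(O)(OEt)2/Et3N/DMAP gives diethyl (2E)-3-[2-(methoxymethoxy)phenyl]but-2-en-1-yl phosphate F4.
- In parallel, commercial achiral (3E)-4,8-dimethylnona-3,7-dien-1-ol (homogeraniol) is converted with I2/PPh3/imidazole into (6E)-9-iodo-2,6-dimethylnona-2,6-diene F5.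
- t-BuLi (2 equiv, Et2O–pentane, −78 °C) turns F5 into [(3E)-4,8-dimethylnona-3,7-dien-1-yl]lithium F6, and ZnBr2 (0.5 equiv) then gives bis[(3E)-4,8-dimethylnona-3,7-dien-1-yl]zinc F7, with the lithium salts removed by centrifugation.
- Chiral NHC–copper-catalysed enantioselective SN2' alkylation of F4 with F7, using the ligand enantiomer that gives (S), builds the same quaternary centre and delivers 19.

**Step 5.** The very lipophilic phenol 8 may be turned over slowly by tyrosinase, or the o-quinone may be lost to side reactions.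
- The fallback moves the enzymatic hydroxylation to the front of the route, onto a small water-soluble phenol. It sets out from 3 and comes back at 11.
- Whole cells of E. coli expressing 4-hydroxyphenylacetate 3-hydroxylase convert 3 into 4-bromobenzene-1,2-diol F8. This enzyme is a two-component flavin-dependent monooxygenase that stops at the catechol stage.
- MOMCl/i-Pr2NEt gives 4-bromo-1,2-bis(methoxymethoxy)benzene F9.
- n-BuLi gives [3,4-bis(methoxymethoxy)phenyl]lithium F10, and Et2AlCl gives diethyl[3,4-bis(methoxymethoxy)phenyl]alane F11.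
- The CuCl2·2H2O/L allylic substitution of 2 with F11, an aryl group without ortho substituents, gives 11 directly.

**Step 11.** Both partners carry a buttressed ortho-OMOM group, so the thermal Ullmann coupling may stall or lead to hydrodeiodination.
- The fallback replaces the aryl halide coupling by a room-temperature oxidative Chan–Lam–Evans coupling of a boronic acid. It sets out from 19 and comes back at 22.
- The ortho-lithiated species 20, made from 19 as in step 10, is quenched with B(OMe)3 to give lithium {2-(methoxymethoxy)-3-[(3S,6E)-3,7,11-trimethyldodeca-1,6,10-trien-3-yl]phenyl}trimethoxyborate F12.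
- Hydrolysis with aq. NH4Cl gives {2-(methoxymethoxy)-3-[(3S,6E)-3,7,11-trimethyldodeca-1,6,10-trien-3-yl]phenyl}boronic acid F13.
- F13 couples with phenol 14 under Cu(OAc)2, pyridine, 4 Å molecular sieves, CH2Cl2, air, rt, to give 22.

## Further compounds
F1 | step 9 | 1-[2-(methoxymethoxy)phenyl]ethanone | CC(=O)c1ccccc1OCOC
F2 | step 9 | ethyl (2E)-3-[2-(methoxymethoxy)phenyl]but-2-enoate | CCOC(=O)/C=C(\C)c1ccccc1OCOC
F3 | step 9 | (2E)-3-[2-(methoxymethoxy)phenyl]but-2-en-1-ol | OC/C=C(\C)c1ccccc1OCOC
F4 | step 9 | diethyl (2E)-3-[2-(methoxymethoxy)phenyl]but-2-en-1-yl phosphate | CCOP(=O)(OCC)OC/C=C(\C)c1ccccc1OCOC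
F5 | step 9 | (6E)-9-iodo-2,6-dimethylnona-2,6-diene | ICC/C=C(\C)CCC=C(C)C
F6 | step 9 | [(3E)-4,8-dimethylnona-3,7-dien-1-yl]lithium | [Li]CC/C=C(\C)CCC=C(C)C
F7 | step 9 | bis[(3E)-4,8-dimethylnona-3,7-dien-1-yl]zinc | CC(C)=CCC/C(C)=C/CC[Zn]CC/C=C(\C)CCC=C(C)C
F8 | step 5 | 4-bromobenzene-1,2-diol | Oc1ccc(Br)cc1O
F9 | step 5 | 4-bromo-1,2-bis(methoxymethoxy)benzene | COCOc1ccc(Br)cc1OCOC
F10 | step 5 | [3,4-bis(methoxymethoxy)phenyl]lithium | COCOc1ccc([Li])cc1OCOC
F11 | step 5 | diethyl[3,4-bis(methoxymethoxy)phenyl]alane | CC[Al](CC)c1ccc(OCOC)c(OCOC)c1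
F12 | step 11 | lithium {2-(methoxymethoxy)-3-[(3S,6E)-3,7,11-trimethyldodeca-1,6,10-trien-3-yl]phenyl}trimethoxyborate | [Li+].COCOc1c([B-](OC)(OC)OC)cccc1[C@](C)(C=C)CC/C=C(\C)CCC=C(C)C
F13 | step 11 | {2-(methoxymethoxy)-3-[(3S,6E)-3,7,11-trimethyldodeca-1,6,10-trien-3-yl]phenyl}boronic acid | COCOc1c(B(O)O)cccc1[C@](C)(C=C)CC/C=C(\C)CCC=C(C)C
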